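Cuts: first the methyl ester C–O bond at C1, leading back to a meso cyclobutane-fused anhydride and its cis-diacid. Next, ring bonds C1–C2 and C3–C4 are cut together, which halves the core into two molecules of (E)-3-(4-methoxy-3-methyl-2-oxopyran-6-yl)but-2-enoic acid. Then come the C=C of that acid (olefination of a 6-acetylpyranone) and the pyranone bonds O1–C2 (lactonisation) and C5–C6 (dianion acylation).
Enabling feature: the ring C1–C4 is the head-to-head syn dimer of one E-enoate. The carboxyl carbons on C1 and C2 lie on the same face and can be spanned by the two peri oxygens of naphthalene-1,8-diol. C3 and C4, each carrying CH3 and the pyranon-6-yl ring, are the stacked β-termini, and only ester versus acid breaks the mirror plane.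
Ring order forward: pyranone, then two copies on the peri diol, then the cyclobutane plus a temporary nine-membered dilactone in one photochemical step. The tether ring is then opened, and a five-membered anhydride is closed and reopened.
Stereochemistry: the alkene geometry and the tether fix all four ring centres relative to one another in the photocycloaddition. The absolute sense comes only from alkaloid-catalysed methanolysis of the meso anhydride. The lactate centre is a spectator that disappears at the ketone stage.

Key step: step 11

Conventions: C1 carries CO2Me, C2 carries CO2H, C3 is next to C2 and C4 is next to C1. Pyr = 4-methoxy-3-methyl-2-oxo-2H-pyran-6-yl.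
Assumption: quinidine-derived catalysts are taken to open the meso anhydride in the sense recalled for unsubstituted cis-cycloalkane-1,2-dicarboxylic anhydrides, which maps onto ester at C1 (R) and acid at C2 (S); the sense would be confirmed by correlation, and the quinine-derived pseudoenantiomer gives the mirror image.

Step 1
Reactants: 1 ethyl (S)-lactate
Product: 2 ethyl (S)-2-[(tert-butyldimethylsilyl)oxy]propanoate
Conditions: TBSCl, imidazole, DMF, 0 °C to rt
Reagents that add atoms: tert-butyldimethylsilyl chloride, CC(C)(C)[Si](C)(C)Cl
Why: Imidazole-promoted silylation of a secondary alcohol is routine, leaves the stereocentre alone and gives an ether that withstands the Grignard base, LDA, DBU and carbonate used up to step 5.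

Step 2
Reactants: 2 ethyl (S)-2-[(tert-butyldimethylsilyl)oxy]propanoate
Product: 3 (S)-2-[(tert-butyldimethylsilyl)oxy]-N-methoxy-N-methylpropanamide
Conditions: MeNH(OMe)·HCl, i-PrMgCl, THF, −20 to 0 °C
Reagents that add atoms: N,O-dimethylhydroxylamine hydrochloride, CNOC.Cl
Why: Ester-to-Weinreb-amide aminolysis with the magnesium amide made in situ is standard for α-silyloxy esters, and any erosion of the (S) centre would not matter because step 7 removes it.

Step 3
Reactants: 4 ethyl 2-methylacetoacetate; 3 (S)-2-[(tert-butyldimethylsilyl)oxy]-N-methoxy-N-methylpropanamide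
Product: 6 ethyl (6S)-6-[(tert-butyldimethylsilyl)oxy]-2-methyl-3,5-dioxoheptanoate, via dilithium dienediolate 5 (not isolated)
Conditions: 4 (1.5 equiv), LDA (3.1 equiv), THF, −78 to 0 °C; then 3, −78 to 0 °C; cold 1 M HCl
Reagents that add atoms: none
Why: In this γ-acylation of a β-keto ester dianion (Weinreb ketone synthesis) the terminal carbon of 5 is the more nucleophilic site and the chelated tetrahedral adduct survives until the quench, so over-addition and proton transfer from the acidic product are both avoided.

Step 4
Reactants: 6 ethyl (6S)-6-[(tert-butyldimethylsilyl)oxy]-2-methyl-3,5-dioxoheptanoate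
Product: 7 6-[(1S)-1-[(tert-butyldimethylsilyl)oxy]ethyl]-4-hydroxy-3-methyl-2H-pyran-2-one
Conditions: DBU, toluene, 60 °C; then 1 M HCl
Reagents that add atoms: none
Why: Base-mediated lactonisation of a 3,5-dioxo ester, in which the C5 enolate oxygen attacks the ester carbonyl (6-exo-trig) and ethoxide leaves, is the standard entry to 4-hydroxy-2-pyranones and is driven by the delocalised vinylogous carboxylate.

Step 5
Reactants: 7 6-[(1S)-1-[(tert-butyldimethylsilyl)oxy]ethyl]-4-hydroxy-3-methyl-2H-pyran-2-one
Product: 8 6-[(1S)-1-[(tert-butyldimethylsilyl)oxy]ethyl]-4-methoxy-3-methyl-2H-pyran-2-one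
Conditions: Me2SO4, K2CO3, acetone, rt to 45 °C
Reagents that add atoms: dimethyl sulfate, COS(=O)(=O)OC
Why: O-Methylation of 4-hydroxy-2-pyranones with dimethyl sulfate and carbonate in acetone is known to favour the 4-methoxy-2-pyranone over the 2-methoxy-4-pyranone isomer, which chromatography would remove if it formed.

Step 6
Reactants: 8 6-[(1S)-1-[(tert-butyldimethylsilyl)oxy]ethyl]-4-methoxy-3-methyl-2H-pyran-2-one
Product: 9 6-[(1S)-1-hydroxyethyl]-4-methoxy-3-methyl-2H-pyran-2-one
Conditions: HF·pyridine, THF, 0 °C to rt
Reagents that add atoms: none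
Why: Fluoride-driven desilylation under weakly acidic conditions frees the carbinol without exposing the pyranone to a basic nucleophile.

Step 7
Reactants: 9 6-[(1S)-1-hydroxyethyl]-4-methoxy-3-methyl-2H-pyran-2-one
Product: 10 6-acetyl-4-methoxy-3-methyl-2H-pyran-2-one
Conditions: Dess–Martin periodinane, CH2Cl2, rt
Reagents that add atoms: none
Why: Dess–Martin oxidation of a secondary heteroaryl carbinol runs under neutral conditions that spare the enol ether and lactone, and it removes the no longer needed lactate stereocentre.

Step 8
Reactants: 10 6-acetyl-4-methoxy-3-methyl-2H-pyran-2-one; 11 tert-butyl diethylphosphonoacetate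
Product: 13 tert-butyl (E)-3-(4-methoxy-3-methyl-2-oxo-2H-pyran-6-yl)but-2-enoate, via sodium phosphonate carbanion 12 (not isolated)
Conditions: 11, NaH, THF, 0 °C; then 10, 0 °C to rt; E isomer separated by chromatography
Reagents that add atoms: none
Why: In this Horner–Wadsworth–Emmons olefination of an activated aryl-type methyl ketone, reversible addition and the bulky tert-butyl ester should favour the E alkene (ester trans to Pyr, cis to methyl), and preforming the carbanion leaves no free base to attack the pyranone.

Step 9
Reactants: 13 tert-butyl (E)-3-(4-methoxy-3-methyl-2-oxo-2H-pyran-6-yl)but-2-enoate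
Product: 14 (E)-3-(4-methoxy-3-methyl-2-oxo-2H-pyran-6-yl)but-2-enoic acid
Conditions: TFA, CH2Cl2, 0 °C to rt
Reagents that add atoms: none
Why: Acidolysis of a tert-butyl ester (alkyl–oxygen cleavage through the tert-butyl cation) needs neither nucleophile nor base, so the pyranone, the enol ether and the E geometry are left untouched.

Step 10
Reactants: 14 (E)-3-(4-methoxy-3-methyl-2-oxo-2H-pyran-6-yl)but-2-enoic acid (2.2 equiv); 15 naphthalene-1,8-diol
Product: 17 naphthalene-1,8-diyl bis[(E)-3-(4-methoxy-3-methyl-2-oxo-2H-pyran-6-yl)but-2-enoate], via 8-hydroxynaphthalen-1-yl monoester 16 (not isolated)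
Conditions: DIC, DMAP (cat.), CH2Cl2, 0 °C to rt, argon, amber glass
Reagents that add atoms: none
Why: Steglich esterification acylates both peri hydroxyls in turn under near-neutral conditions and avoids the vinylketene pathway of acid chloride/amine methods, which could deconjugate or isomerise a β-methyl enoate.

Step 11
Reactants: 17 naphthalene-1,8-diyl bis[(E)-3-(4-methoxy-3-methyl-2-oxo-2H-pyran-6-yl)but-2-enoate]
Product: 19 meso (1R,2S,3R,4S)-3,4-dimethyl-3,4-di(Pyr)cyclobutane-1,2-dicarboxylic acid cyclic naphthalene-1,8-diyl diester (carboxyls cis to each other and to both methyls; both Pyr groups on the opposite face), via 1,4-biradical 18 (not isolated)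
Conditions: hν (365 nm LED), degassed MeCN (5 mM), 0 °C
Reagents that add atoms: none
Why: Proposed new method: light of 365 nm is taken up only by the extended pyranone–enoate chromophore, and the excited arm bonds through its α-carbon to the α-carbon of the ground-state arm, which the peri diester holds parallel at under 4 Å, to give the bis-tertiary, pyranonyl-stabilised 1,4-biradical 18, whose radical centres then recombine to make C3–C4. The closest known reaction type is the covalent-template [2+2] photodimerisation of cinnamate pairs on naphthalene-1,8-diol to β-truxinates, and the new element is a pair of trisubstituted β-methyl-β-heteroaryl enoates that must create two adjacent quaternary carbons. The nine-membered dilactone closes with the C1–C2 bond in a 9-exo-trig sense (both β-carbons stay outside that ring) and the cyclobutane closes by 1,4-biradical recombination, so the overall mode is a straight rather than crossed intramolecular [2+2]. C1 and C2 are set cis because the 1,8-diyl bridge can only span two carboxyls on one ring face, C3 and C4 inherit the E geometry of their arms (methyl cis and Pyr trans to the neighbouring carboxyl), and the mirror-symmetric face-to-face stack places both Pyr groups on the same face, so one meso isomer is expected. The step needs head-to-head regiochemistry, syn facial pairing, retention of both alkene geometries and reaction at the exocyclic alkenes instead of the pyranone C=C bonds: the rigid peri tether secures the first two, pre-stacking at 0 °C lets bonding compete with E/Z isomerisation (itself photoreversible) and with rotation in 18, and the ring alkenes lie out of register. Because 19 retains only isolated pyranone and naphthyl ester chromophores that are transparent at 365 nm, neither cycloreversion nor photo-Fries cleavage is driven.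

Step 12
Reactants: 19 meso tethered cyclobutane diester
Product: 21 meso (1R,2S,3R,4S)-3,4-dimethyl-3,4-di(Pyr)cyclobutane-1,2-dicarboxylic acid, via half-opened hydroxynaphthyl monoester 20 (not isolated)
Conditions: LiOH (4 equiv), degassed THF/H2O, 0 °C; then 1 M HCl
Reagents that add atoms: lithium hydroxide, [Li+].[OH-]
Why: In this saponification by acyl–oxygen cleavage, the aryl esters with their good peri-naphtholate leaving group should react well before the vinylogous-carbonate-like 4-methoxy-2-pyranones, the cis carboxylate formed first assists the second cleavage, and short cold exposure guards C1 and C2 against epimerisation.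

Step 13
Reactants: 21 meso cis-cyclobutane-1,2-dicarboxylic acid
Product: 22 meso 6,7-dimethyl-6,7-di(Pyr)-3-oxabicyclo[3.2.0]heptane-2,4-dione (methyls on the face of the anhydride ring; Pyr groups on the face of the bridgehead hydrogens)
Conditions: (CF3CO)2O, CH2Cl2, 0 °C to rt; evaporation
Reagents that add atoms: none
Why: Dehydration of a cis-1,2-dicarboxylic acid to the five-membered cyclic anhydride with trifluoroacetic anhydride is standard, leaves only volatile material to remove, and the cis ring fusion locks C1 and C2.

Step 14
Reactants: 22 meso cyclobutane-fused anhydride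
Product: 23 target CNP0481603.1 (route numbering 1R,2S,3R,4S)
Conditions: (DHQD)2AQN (20 mol %), MeOH (10 equiv), Et2O/toluene, −20 °C; then 1 M HCl wash
Reagents that add atoms: methanol, CO
Why: In this alkaloid-catalysed desymmetrising alcoholysis of a meso cyclic anhydride, the quinuclidine nitrogen acts as general base for methanol inside the chiral pocket and steers it to the enantiotopic carbonyl on C1, so no new centre is made but the mirror plane is broken to give C1 (ester) R and C2 (acid) S.

Compound list
1 | ethyl (S)-lactate | C[C@H](O)C(=O)OCC | starting material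
2 | ethyl (S)-2-[(tert-butyldimethylsilyl)oxy]propanoate | C[C@H](O[Si](C)(C)C(C)(C)C)C(=O)OCC | intermediate
3 | (S)-2-[(tert-butyldimethylsilyl)oxy]-N-methoxy-N-methylpropanamide | C[C@H](O[Si](C)(C)C(C)(C)C)C(=O)N(C)OC | intermediate
4 | ethyl 2-methylacetoacetate (racemic) | CCOC(=O)C(C)C(C)=O | starting material
5 | dilithium dienediolate (dianion) of 4 | [Li+].[Li+].C=C([O-])C(C)=C([O-])OCC | intermediate
6 | ethyl (6S)-6-[(tert-butyldimethylsilyl)oxy]-2-methyl-3,5-dioxoheptanoate (C2 epimers and enol forms) | C[C@H](O[Si](C)(C)C(C)(C)C)C(=O)CC(=O)C(C)C(=O)OCC | intermediate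
7 | 6-[(1S)-1-[(tert-butyldimethylsilyl)oxy]ethyl]-4-hydroxy-3-methyl-2H-pyran-2-one | C[C@H](O[Si](C)(C)C(C)(C)C)c1cc(O)c(C)c(=O)o1 | intermediate
8 | 6-[(1S)-1-[(tert-butyldimethylsilyl)oxy]ethyl]-4-methoxy-3-methyl-2H-pyran-2-one | C[C@H](O[Si](C)(C)C(C)(C)C)c1cc(OC)c(C)c(=O)o1 | intermediate
9 | 6-[(1S)-1-hydroxyethyl]-4-methoxy-3-methyl-2H-pyran-2-one | C[C@H](O)c1cc(OC)c(C)c(=O)o1 | intermediate
10 | 6-acetyl-4-methoxy-3-methyl-2H-pyran-2-one | CC(=O)c1cc(OC)c(C)c(=O)o1 | intermediate
11 | tert-butyl diethylphosphonoacetate | CCOP(=O)(OCC)CC(=O)OC(C)(C)C | starting material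
12 | sodium carbanion of 11 | [Na+].CCOP(=O)(OCC)[CH-]C(=O)OC(C)(C)C | intermediate
13 | tert-butyl (E)-3-(4-methoxy-3-methyl-2-oxo-2H-pyran-6-yl)but-2-enoate | C/C(=C\C(=O)OC(C)(C)C)c1cc(OC)c(C)c(=O)o1 | intermediate
14 | (E)-3-(4-methoxy-3-methyl-2-oxo-2H-pyran-6-yl)but-2-enoic acid | C/C(=C\C(=O)O)c1cc(OC)c(C)c(=O)o1 | intermediate
15 | naphthalene-1,8-diol | Oc1cccc2cccc(O)c12 | starting material
16 | 8-hydroxynaphthalen-1-yl (E)-3-(Pyr)but-2-enoate | C/C(=C\C(=O)Oc1cccc2cccc(O)c12)c1cc(OC)c(C)c(=O)o1 | intermediate
17 | naphthalene-1,8-diyl bis[(E)-3-(Pyr)but-2-enoate] | C/C(=C\C(=O)Oc1cccc2cccc(OC(=O)/C=C(\C)c3cc(OC)c(C)c(=O)o3)c12)c1cc(OC)c(C)c(=O)o1 | intermediate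
18 | 1,4-biradical (C1–C2 made, nine-membered ring closed, radical centres at C3 and C4) | O5C(=O)[C@@H]([C](C)c1cc(OC)c(C)c(=O)o1)[C@H](C(=O)Oc6cccc7cccc5c67)[C](C)c1cc(OC)c(C)c(=O)o1 | intermediate
19 | meso tethered cyclobutane, cyclic naphthalene-1,8-diyl diester | O5C(=O)[C@@H]1[C@H](C(=O)Oc6cccc7cccc5c67)[C@@](C)(c2cc(OC)c(C)c(=O)o2)[C@@]1(C)c1cc(OC)c(C)c(=O)o1 | intermediate
20 | half-opened 8-hydroxynaphthalen-1-yl hydrogen diester (racemic, one enantiomer drawn, neutral form) | OC(=O)[C@@H]1[C@H](C(=O)Oc3cccc4cccc(O)c34)[C@@](C)(c2cc(OC)c(C)c(=O)o2)[C@@]1(C)c1cc(OC)c(C)c(=O)o1 | intermediate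
21 | meso (1R,2S,3R,4S)-3,4-dimethyl-3,4-di(Pyr)cyclobutane-1,2-dicarboxylic acid | OC(=O)[C@@H]1[C@H](C(=O)O)[C@@](C)(c2cc(OC)c(C)c(=O)o2)[C@@]1(C)c1cc(OC)c(C)c(=O)o1 | intermediate
22 | meso cyclobutane-fused cyclic anhydride | O3C(=O)[C@@H]1[C@H](C3=O)[C@@](C)(c2cc(OC)c(C)c(=O)o2)[C@@]1(C)c1cc(OC)c(C)c(=O)o1 | intermediate
23 | CNP0481603.1; with the acid carbon as position 1: (1S,2R,3S,4R)-2-(methoxycarbonyl)-3,4-bis(4-methoxy-3-methyl-2-oxo-2H-pyran-6-yl)-3,4-dimethylcyclobutane-1-carboxylic acid | COC(=O)[C@@H]1[C@H](C(=O)O)[C@@](C)(c2cc(OC)c(C)c(=O)o2)[C@@]1(C)c1cc(OC)c(C)c(=O)o1 | target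

Total step count: 14. Longest linear sequence: 14 steps (1 to 23); 4, 11 and 15 enter as bought materials.

Steps most likely to fail

Step 11. The excited arm may relax by E/Z isomerisation faster than it bonds. The hindered biradical may also fall back to the two alkenes instead of joining two quaternary carbons. It may further rotate about C2–C3 or C1–C4 before closure and so lose the relative configuration. The fallback uses known chemistry, namely the topochemical solid-state [2+2] photodimerisation of diamine double salts of E-cinnamic-type acids, which gives head-to-head syn dimers. It sets out from 14 and comes back at 21, bypassing 17 and 19. Two equivalents of 14 would be crystallised with one of ethane-1,2-diamine from methanol to the double salt ethane-1,2-diammonium bis[(E)-3-(Pyr)but-2-enoate] F1, in which the dication pins two carboxylates side by side. The powdered crystals would be irradiated at 365 nm between glass plates, where the lattice blocks isomerisation and bond rotation. This should give the ethane-1,2-diammonium cyclobutane-1,2-dicarboxylate F2. Acidification with 1 M HCl and extraction would then deliver 21.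

Step 12. Hydroxide may open the pyranone lactones in competition with the hindered, neopentyl-type aryl esters. It may also enolise the activated esters and epimerise C1 or C2 to the trans series, which cannot close the anhydride. The fallback avoids hydroxide altogether, sets out from 19 and comes back at 21. The aryl esters would serve as active esters in an alcoholysis with allyl alcohol (Et3N, DMAP, CH2Cl2, rt), which should release the template and give the meso diallyl cyclobutane-1,2-dicarboxylate F3. Tsuji–Trost deallylation (Pd(PPh3)4 cat., morpholine, THF, rt) would then free both acids under neutral conditions.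

Step 14. The methyl groups on the anhydride face and the bulky Pyr groups may crowd the catalyst pocket and weaken the discrimination between the enantiotopic carbonyls. A slow catalysed reaction may let uncatalysed methanolysis compete. The sense of induction may also differ from that of simple anhydrides. The fallback replaces catalysis by classical resolution, sets out from 22 and comes back at 23. Achiral methanolysis (MeOH, Et3N, CH2Cl2, rt) would give 23 together with its mirror-image hemiester F4. Treatment with 1-phenylethylamine (whichever enantiomer crystallises preferentially with 23) and fractional crystallisation would isolate the less soluble diastereomeric salt, the 1-phenylethylammonium salt of 23 F5; a trial crystallisation would settle the choice. Partition between 1 M HCl and ethyl acetate would return 23.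

Further compounds
F1 | step 11 | ethane-1,2-diammonium bis[(E)-3-(Pyr)but-2-enoate] | [NH3+]CC[NH3+].C/C(=C\C(=O)[O-])c1cc(OC)c(C)c(=O)o1.C/C(=C\C(=O)[O-])c1cc(OC)c(C)c(=O)o1
F2 | step 11 | ethane-1,2-diammonium salt of meso diacid 21 | [NH3+]CC[NH3+].[O-]C(=O)[C@@H]1[C@H](C(=O)[O-])[C@@](C)(c2cc(OC)c(C)c(=O)o2)[C@@]1(C)c1cc(OC)c(C)c(=O)o1
F3 | step 12 | meso diallyl 3,4-dimethyl-3,4-di(Pyr)cyclobutane-1,2-dicarboxylate | C=CCOC(=O)[C@@H]1[C@H](C(=O)OCC=C)[C@@](C)(c2cc(OC)c(C)c(=O)o2)[C@@]1(C)c1cc(OC)c(C)c(=O)o1
F4 | step 14 | mirror-image hemiester (enantiomer of 23) | COC(=O)[C@H]1[C@@H](C(=O)O)[C@](C)(c2cc(OC)c(C)c(=O)o2)[C@]1(C)c1cc(OC)c(C)c(=O)o1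
F5 | step 14 | 1-phenylethylammonium salt of 23 (one enantiomer of the amine, drawn without its configuration) | CC([NH3+])c1ccccc1.COC(=O)[C@@H]1[C@H](C(=O)[O-])[C@@](C)(c2cc(OC)c(C)c(=O)o2)[C@@]1(C)c1cc(OC)c(C)c(=O)o1
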